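(The runs are calculated with constants of no real substance, and the scatter is random.)

Late in Thursday's run the free monomer falls along a first-order line. In this pseudo-first-order picture the slope is proportional to [living end], so I read [living end] from it, though the readings do not count chains.

| setting | Friday's | Monday's | Thursday's | flask |
|---|---|---|---|---|
| free monomer | 2 M | 2 M | 3 M | 2.0 M |
| initiator | 1.7 mol% | 6.8 mol% | 3.4 mol% | 3.4 mol% |
| impurity | 65 mM | 65 mM | 65 mM | 65 mM |
| remark | run made earlier | run made earlier | run made earlier |  |
| time |  |  |  | 25 min |

| run | time / min | monomer in chains / % | free monomer / % |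
|---|---|---|---|
| Friday's | 0.833 | 1.1 | 99.2 |
| Friday's | 2.50 | 2.4 | 97.9 |
| Friday's | 4.00 | 4.5 | 95.5 |
| Friday's | 6.00 | 6.8 | 93.3 |
| Friday's | 10.0 | 11.7 | 89.0 |
| Friday's | 12.0 | 13.3 | 87.0 |
| Friday's | 15.0 | 16.6 | 84.4 |
| Monday's | 1.33 | 4.9 | 94.6 |
| Monday's | 2.00 | 8.2 | 90.4 |
| Monday's | 3.00 | 15.6 | 84.2 |
| Monday's | 4.00 | 24.4 | 76.6 |
| Monday's | 6.00 | 39.2 | 61.5 |
| Monday's | 10.0 | 63.7 | 36.8 |
| Monday's | 15.0 | 81.7 | 18.7 |
| Thursday's | 3.00 | 14.4 | 85.9 |
| Thursday's | 6.00 | 33.6 | 67.8 |
| Thursday's | 10.0 | 51.5 | 47.4 |
| Thursday's | 12.0 | 60.3 | 39.7 |
| Thursday's | 15.0 | 69.9 | 30.2 |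

(standard deviation of a reading: 0.5 percentage points)

* whether the average number of monomer units in a chain (chains begun, living or dead) reaches 20 by 25 min (no / yes)
* average number of monomer units in a chain (chains begun, living or dead) at 25 min

- the average divides the monomer in chains by the number of chains begun, living and dead together
- the earlier runs do not show the number of chains; that part of a forecast is a guess

Begin with growth as the main step. Late in Thursday's run the slope reads 0.0902 min⁻¹, and that run's initiator exceeds its impurity by 37.0 mM, which I take as its [living end]. If the flask's whole 68.0 mM of initiator began chains at that slope per end, the length at 25 min would be 28.9.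

Now add impurity as a step that removes initiator before any chain begins. The flask then keeps 3.00 mM of ends, and the length becomes 111.

Last comes the competition for initiator, which I read from Friday's run. Its slope of 0.0119 min⁻¹ reads as 4.87 mM of ends out of 34.0 mM of initiator, and I let impurity have the remainder. Treat free monomer as near its charge while initiator lasts: then [living end] = σ ln(impurity charged / impurity left). Friday's run gives a reading of 8.20 mM for σ at its 2 M of free monomer, the crossover level, meaning the [impurity] at which impurity and free monomer take initiator equally fast; it is a selectivity factor in concentration form.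

The flask has the same 2.0 M of free monomer, and if all its initiator reacts, its ends equal the impurity left plus the 3.00 mM surplus. Trying 3 times Friday's ends, 14.6 mM, the rule returns 14.1 mM. I therefore commit to about 14.4 mM of ends and a length of 81.2, more than the 20 wanted.

The forecast differs from this reckoning. On reaching 20 it says no, and it gives a length of 15: “Reaching 20 looks unlikely”. Its length rests on a guess of about 68 mM of chains, where I count 14.4 mM.

On reaching 20 the flask gives yes, and its length at 25 min is 71.7. The length passes 20 after 5.91 min, with 15.3% of the free monomer reacted.

    free monomer + initiator → living end + monomer in chains (k = 0.00190 L mol⁻¹ s⁻¹)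
    initiator + impurity → spent initiator (k = 0.380 L mol⁻¹ s⁻¹)
    free monomer + living end → monomer in chains + living end, rate k3*[living end]*[free monomer] (k = 0.0370 L mol⁻¹ s⁻¹)

Through σ, the 20% of its charge of impurity left in the flask at 25.0 min reckons as 13.3 mM of ends, and the flask holds 0.0158 M of living end.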